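The runs were generated by integration for substances that don't exist; the scatter is artificial.

The product asked for, complex with one exchanged, is a way station: in both earlier runs complex with two exchanged grows behind it.

| flask | starting complex | incoming ligand | remark | time |
|---|---|---|---|---|
| beta | 0.38 M | 0.25 M | run made earlier |  |
| zeta | 0.12 M | 0.25 M | run made earlier |  |
| autumn | 0.25 M | 0.250 M |  | 20 min |
| summer | 0.25 M | 0.500 M |  | 20 min |
| dawn | 0.25 M | 0.625 M |  | 20 min |

| run | time / min | complex with one exchanged / % | complex with two exchanged / % |
|---|---|---|---|
| beta | 2.50 | 11.3 | 0.9 |
| beta | 5.00 | 19.4 | 1.4 |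
| beta | 8.00 | 21.7 | 1.2 |
| beta | 10.0 | 26.5 | 2.6 |
| beta | 12.0 | 26.4 | 2.7 |
| zeta | 2.50 | 14.3 | 0.2 |
| zeta | 5.00 | 21.1 | 0 |
| zeta | 8.00 | 28.7 | 2.3 |
| zeta | 10.0 | 33.2 | 3.8 |
| zeta | 12.0 | 35.3 | 6.0 |

(each reading ± 1 percentage point)

1. final complex with one exchanged, as a percentage of the starting complex charged, for each flask in turn (autumn, summer, dawn)

- no earlier run changes the charge of incoming ligand; that part of a forecast is a guess

Anna and Ben dispute what the ligand charge does. Both take starting complex as what the two products leave. In zeta that is 78.9% at 5.00 min and 58.7% at 12.0 min. Both measure progress by exposure, the natural log of charged over remaining starting complex. In zeta it reaches 0.237, then 0.533.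

Anna holds [incoming ligand] at its charge: exposure grows with ligand charge and time, at 0.178 /M/min. So dawn converts 89.1% of its starting complex in 20 min, and she expects more ligand to keep giving more product.

Ben objects that both exchanges use the same ligand, so [incoming ligand] stands in both rates and cancels from their ratio. He reads that ratio, the selectivity factor. Complex with two exchanged gains this factor times [complex with one exchanged] per unit of exposure. Taking the area under complex with one exchanged against exposure, through the readings at 5.00 min and 12.0 min, zeta gives 0.553. The same reckoning on beta gives 0.563. These are rough readings: zeta's rests on 6.0%, with a scatter of 1 percentage point.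

The inverse of zeta's reading, 1.81, is the crossing ratio: the value of [complex with one exchanged]/[starting complex] at which making equals using. On the series curve that happens at exposure 1.32, at a height of 48.0%, whatever the ligand.

I side with Ben. With charges held, which flatters the exposures, autumn reaches 0.888, short of the crossing. Summer reaches 1.78 and dawn 2.22, both beyond it. So I expect summer and dawn a little under 48.0%, and autumn lower.

The forecast stands on Ben's side with a higher top than mine: 41%, 53% and 53%, with dawn “just past the intermediate's maximum”.

Autumn, summer and dawn give 35.9%, 45.4% and 44.2% of complex with one exchanged.

    complex with one exchanged + incoming ligand ⇌ leaving ligand + complex with two exchanged (K = 2.99, k = 0.00158 /M/s)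
    leaving ligand → by-product carried off (k = 0.0652 /s)
    starting complex + incoming ligand ⇌ leaving ligand + complex with one exchanged (K = 0.333, k = 0.00382 /M/s)
    starting complex + complex with one exchanged → side product (k = 0.00160 /M/s)

In dawn, the ratio went from 1.58 at 10.0 min to 3.79 at 20.0 min, through 1.81, while complex with one exchanged fell from 47.0% to 44.2%. Autumn is Anna's ground: its ratio at 20.0 min was 0.843, below the crossing, and complex with one exchanged had risen from 29.1% to 35.9%. By 200 min, autumn's ratio stood at 7.03, above the crossing, with complex with one exchanged down to 24.6%.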